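**Strategy.** The target is a pyrrole-2-carbaldehyde whose ring carbon C3 carries an unbranched, stereocentre-free C23 chain. The route rests on cutting that chain between its second and third carbons (counted from C3), pairing a 2-(pyrrol-3-yl)ethyl radical with the henicosyl radical released from inexpensive docosanoic acid. A single mixed Kolbe electrolysis makes this C(sp3)–C(sp3) bond, adds 21 carbons at once and closes no ring. Its precursor is a 3-(pyrrol-3-yl)propanoic acid whose ring is shielded from anodic oxidation by an N-tosyl group and a C2 methyl ester; the ester is later taken to the aldehyde while the sulfonyl group is still in place.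

Key step: step 4

Remark: Ts (tosyl) is the 4-methylphenylsulfonyl group; all four starting materials are assumed to be purchasable; chain carbons are counted outwards from ring carbon C3.

**Step 1**
Reactants: 1 methyl 3-bromo-1H-pyrrole-2-carboxylate; 2 p-toluenesulfonyl chloride
Product: 4 methyl 3-bromo-1-tosylpyrrole-2-carboxylate, via sodium 3-bromo-2-(methoxycarbonyl)pyrrol-1-ide 3 (not isolated)
Conditions: NaH (1.2 equiv), DMF, 0 °C; then TsCl (1.2 equiv), 0 °C → rt
Reagents that add atoms: p-toluenesulfonyl chloride (compound 2), Cc1ccc(cc1)S(=O)(=O)Cl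
Why: The N–H, acidified by the C2 ester, is deprotonated irreversibly by NaH and the anion is sulfonylated at nitrogen (N-sulfonylation of a pyrrolide), which also deactivates the ring for the later anodic step.

**Step 2**
Reactants: 4 methyl 3-bromo-1-tosylpyrrole-2-carboxylate; 5 benzyl acrylate
Product: 6 benzyl (E)-3-[2-(methoxycarbonyl)-1-tosylpyrrol-3-yl]prop-2-enoate
Conditions: Pd(OAc)2 (5 mol%), P(o-tol)3 (12 mol%), Et3N (2.5 equiv), DMF, 100 °C
Reagents that add atoms: benzyl acrylate (compound 5), C=CC(=O)OCc1ccccc1
Why: Mizoroki–Heck reaction, in which oxidative addition of the electron-poor C3–Br bond to zerovalent palladium, syn insertion of the acrylate and syn β-hydride elimination should give the E alkene, whose geometry is erased in step 3.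

**Step 3**
Reactants: 6 benzyl (E)-3-[2-(methoxycarbonyl)-1-tosylpyrrol-3-yl]prop-2-enoate
Product: 8 3-[2-(methoxycarbonyl)-1-tosylpyrrol-3-yl]propanoic acid, via benzyl 3-[2-(methoxycarbonyl)-1-tosylpyrrol-3-yl]propanoate 7 (not isolated)
Conditions: H2 (1 atm), 10% Pd/C, EtOAc/MeOH, rt
Reagents that add atoms: none
Why: Catalytic hydrogenation saturates the conjugated alkene and the same catalyst then hydrogenolyses the benzyl ester, so one operation frees the acid while the methyl ester, the N-sulfonyl group and the electron-poor pyrrole ring stay untouched.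

**Step 4**
Reactants: 8 3-[2-(methoxycarbonyl)-1-tosylpyrrol-3-yl]propanoic acid; 9 docosanoic acid
Product: 12 methyl 1-tosyl-3-tricosylpyrrole-2-carboxylate, via 2-[2-(methoxycarbonyl)-1-tosylpyrrol-3-yl]ethyl radical 10 (not isolated), via henicosyl radical 11 (not isolated)
Conditions: undivided cell, smooth Pt anode and Pt cathode, 8 (1 equiv), 9 (6 equiv), NaOMe (5 mol% of total acid), MeOH, 55 °C, constant current ca. 0.15 A cm−2 with periodic polarity reversal, stopped while the electrolyte is still faintly acidic
Reagents that add atoms: docosanoic acid (compound 9), CCCCCCCCCCCCCCCCCCCCCC(=O)O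
Why: Each carboxylate is oxidised by one electron at the platinum anode and loses CO2, so the primary radicals 10 and 11 arise side by side in the dense carboxylate layer at the electrode and combine to form the bond between the second and third chain carbons. The closest known reaction type is the mixed Kolbe electrolysis of two aliphatic acids with the cheaper one in excess, as used to homologate long-chain fatty acids, and 3-arylpropanoic acids are competent partners in it. No ring is closed and no stereocentre is created, so only chemoselectivity matters. Cross-coupling of the valuable acid is favoured statistically by the sixfold excess of 9, and the non-polar homodimer of 11 (dotetracontane) should be removable by crystallisation and filtration through silica. Oxidation of the carboxylate rather than the heterocycle is secured by the N-tosyl and C2 ester groups, which raise the oxidation potential of the ring, and radical 10 is primary and separated from the ring by a CH2 group, so it should not be oxidised on to a cation (no Hofer–Moest products). Keeping the electrolyte weakly acidic by partial neutralisation and early termination keeps methoxide away from the base-labile N-sulfonyl group.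

**Step 5**
Reactants: 12 methyl 1-tosyl-3-tricosylpyrrole-2-carboxylate
Product: 13 (1-tosyl-3-tricosylpyrrol-2-yl)methanol
Conditions: i-Bu2AlH (DIBAL-H, 2.5 equiv), CH2Cl2/toluene, −40 → 0 °C; aq. potassium sodium tartrate
Reagents that add atoms: none
Why: Ester-to-alcohol reduction with an aluminium hydride at low temperature, which should leave the N–S bond intact, while the deliberately retained electron-withdrawing N-sulfonyl group stops the pyrrol-2-ylmethanol from ionising to an azafulvenium ion and self-condensing.

**Step 6**
Reactants: 13 (1-tosyl-3-tricosylpyrrol-2-yl)methanol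
Product: 14 1-tosyl-3-tricosylpyrrole-2-carbaldehyde
Conditions: activated MnO2 (15 equiv), CH2Cl2, rt
Reagents that add atoms: none
Why: Heterogeneous MnO2 oxidation of a heteroaryl (benzylic-type) primary carbinol should stop cleanly at the aldehyde, and nothing else in the molecule is oxidisable under these conditions.

**Step 7**
Reactants: 14 1-tosyl-3-tricosylpyrrole-2-carbaldehyde
Product: 15 3-tricosyl-1H-pyrrole-2-carbaldehyde
Conditions: LiOH·H2O (3 equiv), THF/H2O (4:1), rt → 40 °C; then aq. NH4Cl
Reagents that add atoms: none
Why: Nucleophilic N-desulfonylation by hydroxide at sulfur, made easy because the departing pyrrolide is stabilised by the C2 formyl group, while the aldehyde is non-enolisable and hydroxide (unlike methoxide) generates no methyl sulfonate that could N-alkylate the product.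

**Compound list**

1 | methyl 3-bromo-1H-pyrrole-2-carboxylate | COC(=O)c1[nH]ccc1Br | starting material
2 | p-toluenesulfonyl chloride | Cc1ccc(cc1)S(=O)(=O)Cl | starting material
3 | sodium 3-bromo-2-(methoxycarbonyl)pyrrol-1-ide (formed and consumed in step 1) | COC(=O)c1c(Br)cc[n-]1.[Na+] | intermediate
4 | methyl 3-bromo-1-tosylpyrrole-2-carboxylate | COC(=O)c1c(Br)ccn1S(=O)(=O)c1ccc(C)cc1 | intermediate
5 | benzyl acrylate | C=CC(=O)OCc1ccccc1 | starting material
6 | benzyl (E)-3-[2-(methoxycarbonyl)-1-tosylpyrrol-3-yl]prop-2-enoate | COC(=O)c1c(/C=C/C(=O)OCc2ccccc2)ccn1S(=O)(=O)c1ccc(C)cc1 | intermediate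
7 | benzyl 3-[2-(methoxycarbonyl)-1-tosylpyrrol-3-yl]propanoate (formed and consumed in step 3) | COC(=O)c1c(CCC(=O)OCc2ccccc2)ccn1S(=O)(=O)c1ccc(C)cc1 | intermediate
8 | 3-[2-(methoxycarbonyl)-1-tosylpyrrol-3-yl]propanoic acid (precursor of the key step) | COC(=O)c1c(CCC(=O)O)ccn1S(=O)(=O)c1ccc(C)cc1 | intermediate
9 | docosanoic acid | CCCCCCCCCCCCCCCCCCCCCC(=O)O | starting material
10 | 2-[2-(methoxycarbonyl)-1-tosylpyrrol-3-yl]ethyl radical (formed and consumed in step 4) | [CH2]Cc1ccn(S(=O)(=O)c2ccc(C)cc2)c1C(=O)OC | intermediate
11 | henicosyl radical (formed and consumed in step 4) | [CH2]CCCCCCCCCCCCCCCCCCCC | intermediate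
12 | methyl 1-tosyl-3-tricosylpyrrole-2-carboxylate (product of the key step) | CCCCCCCCCCCCCCCCCCCCCCCc1ccn(S(=O)(=O)c2ccc(C)cc2)c1C(=O)OC | intermediate
13 | (1-tosyl-3-tricosylpyrrol-2-yl)methanol | CCCCCCCCCCCCCCCCCCCCCCCc1ccn(S(=O)(=O)c2ccc(C)cc2)c1CO | intermediate
14 | 1-tosyl-3-tricosylpyrrole-2-carbaldehyde | CCCCCCCCCCCCCCCCCCCCCCCc1ccn(S(=O)(=O)c2ccc(C)cc2)c1C=O | intermediate
15 | 3-tricosyl-1H-pyrrole-2-carbaldehyde | CCCCCCCCCCCCCCCCCCCCCCCc1cc[nH]c1C=O | target

**Step count and risk**

Total step count: 7. Longest linear sequence: 7 steps (1 → 15); compounds 2, 5 and 9 enter as single-step partners.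

Steps most likely to fail:

1. Step 4 (mixed Kolbe electrolysis). The anode may foul with waxy hydrocarbon so that the current collapses. The heteroaromatic ring may be oxidised in competition with the carboxylate. The N-sulfonyl group may be solvolysed if the electrolyte drifts alkaline. Statistical homocoupling may consume the pyrrole acid. Fallback (olefination instead of radical coupling, setting out from 6 and returning at 12): Lemieux–Johnson cleavage of the acrylate double bond of 6 (OsO4 cat., NaIO4, 2,6-lutidine, dioxane/H2O) should give methyl 3-formyl-1-tosylpyrrole-2-carboxylate F1. Separately, commercial 1-bromodocosane and PPh3 in hot toluene should give docosyltriphenylphosphonium bromide F2, which NaN(SiMe3)2 in THF at −78 °C converts into docosylidenetriphenylphosphorane F3. A Wittig reaction of F3 with F1 should give methyl 1-tosyl-3-[(Z)-tricos-1-enyl]pyrrole-2-carboxylate F4 (the alkene geometry is immaterial), and hydrogenation over Pd/C in EtOAc/THF then gives 12.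

2. Step 2 (Heck coupling). Oxidative addition at the hindered C3 position next to the ester may be sluggish, and reductive debromination or acrylate polymerisation may compete at 100 °C. Fallback (sp2–sp3 cross-coupling at the saturated oxidation level, setting out from 4 and returning at 8): zinc dust activated with LiCl in THF inserts into commercial tert-butyl 3-bromopropanoate to give (3-tert-butoxy-3-oxopropyl)zinc bromide F5. Negishi coupling of F5 with 4 (Pd(OAc)2, SPhos, THF, 50 °C) should give tert-butyl 3-[2-(methoxycarbonyl)-1-tosylpyrrol-3-yl]propanoate F6. CF3CO2H in CH2Cl2 then cleaves the tert-butyl ester to acid 8, bypassing 6 and 7.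

3. Step 5 (hydride reduction). Hydride attack at sulfur may remove the N-sulfonyl group prematurely, after which the unprotected carbinol ionises and oligomerises or is over-reduced; poor solubility of the waxy ester in the cold may also leave the reduction incomplete. Fallback (McFadyen–Stevens route that never passes through a carbinol, setting out from 12 and returning at the target 15): heating 12 with excess N2H4·H2O in EtOH/THF should convert the ester into the hydrazide and strip the N-sulfonyl group by attack at sulfur, giving 3-tricosyl-1H-pyrrole-2-carbohydrazide F7. TsCl (compound 2) in pyridine at 0 °C should sulfonylate the terminal nitrogen to N'-tosyl-3-tricosyl-1H-pyrrole-2-carbohydrazide F8. Heating F8 with Na2CO3 in ethylene glycol at 160 °C should then deliver 15 directly, so that steps 6 and 7 fall away.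

**Further compounds**

F1 | step 4 | methyl 3-formyl-1-tosylpyrrole-2-carboxylate | COC(=O)c1c(C=O)ccn1S(=O)(=O)c1ccc(C)cc1
F2 | step 4 | docosyltriphenylphosphonium bromide | CCCCCCCCCCCCCCCCCCCCCC[P+](c1ccccc1)(c1ccccc1)c1ccccc1.[Br-]
F3 | step 4 | docosylidenetriphenylphosphorane | CCCCCCCCCCCCCCCCCCCCCC=P(c1ccccc1)(c1ccccc1)c1ccccc1
F4 | step 4 | methyl 1-tosyl-3-[(Z)-tricos-1-enyl]pyrrole-2-carboxylate | CCCCCCCCCCCCCCCCCCCCC/C=C\c1ccn(S(=O)(=O)c2ccc(C)cc2)c1C(=O)OC
F5 | step 2 | (3-tert-butoxy-3-oxopropyl)zinc bromide | CC(C)(C)OC(=O)CC[Zn]Br
F6 | step 2 | tert-butyl 3-[2-(methoxycarbonyl)-1-tosylpyrrol-3-yl]propanoate | COC(=O)c1c(CCC(=O)OC(C)(C)C)ccn1S(=O)(=O)c1ccc(C)cc1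
F7 | step 5 | 3-tricosyl-1H-pyrrole-2-carbohydrazide | CCCCCCCCCCCCCCCCCCCCCCCc1cc[nH]c1C(=O)NN
F8 | step 5 | N'-tosyl-3-tricosyl-1H-pyrrole-2-carbohydrazide | CCCCCCCCCCCCCCCCCCCCCCCc1cc[nH]c1C(=O)NNS(=O)(=O)c1ccc(C)cc1
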